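**Plan**
- Retrosynthetic cuts: the two acetates (C2, C9); ring B at C3=C4 (ring-closing metathesis); C6–Cl (from C6–OH) and C5–C6 (butadienylation of a C6 aldehyde); the lactone C19–O7 bond; then ring A at C1–C10 and C11–C12 by a Diels–Alder reaction, with the 13,14-epoxide traced back to an alkene and the 11-OH to a formyl group.
- Enabling feature: ring A (C1, C10, C11, C12, C13, C14) is a cyclohexane whose 13,14-epoxide marks the alkene of a cyclohexene retron, with oxygen on C12 (dienyl ester terminus) and on C11 (from an endo formyl group); the two carbinols C2 and C9 flank the C1–C10 bond, so one silicon atom can bridge O2 and O9 as a temporary tether.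
- Forward: fragment 1 (C6–C11, C17–C20) from L-arabinose; fragment 2 (C1–C3, C12–C15, with the butyrate in place); silaketal union; the cycloaddition forms ring A and a temporary seven-membered ring; ring A is oxidised; the C4/C5/C16 diene is added at C6; the lactone is closed; chloride is installed; ring B is closed by metathesis; the silicon is removed and the diol acetylated.
- Stereochemistry: C7 and C9 from L-arabinose; C8 by exo addition to a furanos-3-ulose, C17 in the same aldol; C2 by catalytic asymmetric vinylation; C1, C10, C11, C12 in the Diels–Alder step; C13/C14 by epoxidation anti to the two axial methyl groups; C6 by chelation-controlled addition, then inversion with chloride.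

Key step: step 13

Remark: briarane numbering (C1–C20) is used for all intermediates, α/β refer to ring A drawn with the C15 methyl up (β), and tetrabutylammonium malondialdehyde enolate and 2-(triphenylphosphoranylidene)propanal are taken as commercial.

Step 1
Reactants: 1 L-arabinose
Product: 2 5-O-(tert-butyldiphenylsilyl)-L-arabinofuranose (anomeric mixture)
Conditions: TBDPSCl, pyridine, 0 °C to rt
Reagents that add atoms: tert-butyl(chloro)diphenylsilane CC(C)(C)[Si](Cl)(c1ccccc1)c1ccccc1
Why: Regioselective O-silylation of the primary hydroxyl traps the sugar in its furanose form; no stereocentre is changed.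

Step 2
Reactants: 2 5-O-(tert-butyldiphenylsilyl)-L-arabinofuranose
Product: 3 5-O-(tert-butyldiphenylsilyl)-1,2-O-isopropylidene-β-L-arabinofuranose
Conditions: 2,2-dimethoxypropane, acetone, CSA (cat.), rt
Reagents that add atoms: 2,2-dimethoxypropane COC(C)(C)OC
Why: Acid-catalysed ketalisation bridges the cis anomeric and C7 (sugar C2) oxygens of the β-furanose, leaving only the C8 (sugar C3) hydroxyl free.

Step 3
Reactants: 3 5-O-(tert-butyldiphenylsilyl)-1,2-O-isopropylidene-β-L-arabinofuranose
Product: 4 5-O-(tert-butyldiphenylsilyl)-1,2-O-isopropylidene-β-L-threo-pentofuranos-3-ulose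
Conditions: Dess–Martin periodinane, CH2Cl2, rt
Reagents that add atoms: none
Why: Dess–Martin oxidation of the only free secondary alcohol should give the C8 ketone without touching the ketal or the silyl ether.

Step 4
Reactants: 4 furanos-3-ulose; 5 tert-butyl propanoate
Product: 6 tert-butyl (2R)-2-[5-O-(tert-butyldiphenylsilyl)-1,2-O-isopropylidene-β-L-lyxofuranos-3-C-yl]propanoate
Conditions: LiN(iPr)2, THF, −78 °C, 5; then 4, −78 °C
Reagents that add atoms: none
Why: Aldol addition of the lithium E(O)-enolate: attack on the exo face of the cis-fused dioxolane–furanose sets C8 (OH cis to the acetonide), and a closed Zimmerman–Traxler chair with the tert-butoxy group over the unhindered ring-oxygen flank should set C17.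

Step 5
Reactants: 6 branched furanose ester
Product: 8 open-chain 6,7,8,9-tetrol (10-O-TBDPS; tert-butyl C19 ester; C7, C8, C9, C17 as in 6), via lactol 7 (not isolated)
Conditions: AcOH–H2O (4:1), 70 °C; then NaBH4, EtOH, 0 °C
Reagents that add atoms: none
Why: Hydrolysis of the anomeric ketal followed by borohydride reduction of the lactol opens the furanose; the hindered tert-butyl ester resists lactonisation and no stereocentre is touched.

Step 6
Reactants: 8 open-chain tetrol
Product: 9 6,7-O-isopropylidene derivative of 8 (8-OH and 9-OH free)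
Conditions: 2-methoxypropene, PPTS (cat.), DMF, 0 °C
Reagents that add atoms: 2-methoxypropene COC(C)=C
Why: Kinetic isopropylidenation engages the primary 6-OH and closes the five-membered dioxolane onto the 7-OH, leaving the 9-OH and the tertiary 8-OH free.

Step 7
Reactants: 9 acetonide silyl ether
Product: 10 8,9,10-triol (6,7-acetonide; tert-butyl ester)
Conditions: Bu4NF, AcOH, THF, 0 °C to rt
Reagents that add atoms: none
Why: Fluoride-mediated desilylation, buffered with acetic acid to avoid retro-aldol cleavage, releases the primary 10-OH.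

Step 8
Reactants: 10 triol; 11 2-(triphenylphosphoranylidene)propanal
Product: 13 fragment 1: E enal (C10=C11 with C20 methyl and formyl group; 9-OH and 8-OH free; 6,7-acetonide; tert-butyl ester), via hydroxy aldehyde 12 (not isolated)
Conditions: TEMPO (cat.), N-chlorosuccinimide, Bu4NCl (cat.), CH2Cl2–aq. NaHCO3/K2CO3, 0 °C; then 11, CH2Cl2, rt
Reagents that add atoms: none
Why: Nitroxyl-catalysed oxidation selective for the primary alcohol, then Wittig olefination with the stabilised ylide, should give the E trisubstituted enal in which C9 is cis to the C20 methyl.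

Step 9
Reactants: 14 tetrabutylammonium (E)-3-oxoprop-1-en-1-olate
Product: 15 (E)-3-oxoprop-1-en-1-yl butanoate
Conditions: butanoyl chloride, CH2Cl2, −78 to 0 °C
Reagents that add atoms: butanoyl chloride CCCC(Cl)=O
Why: O-Acylation of the malondialdehyde enolate gives the E enol ester, which carries the future C12 butyrate.

Step 10
Reactants: 15 (E)-3-oxoprop-1-en-1-yl butanoate; 11 2-(triphenylphosphoranylidene)propanal
Product: 16 (1E,3E)-4-methyl-5-oxopenta-1,3-dien-1-yl butanoate
Conditions: CH2Cl2, rt
Reagents that add atoms: none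
Why: Wittig olefination with the stabilised formyl ylide is E-selective and fixes the C1=C14 geometry with the C15 methyl cis to C13.

Step 11
Reactants: 16 dienal
Product: 17 fragment 2: (1E,3E,5S)-5-hydroxy-4-methylhepta-1,3,6-trien-1-yl butanoate
Conditions: Zn(CH=CH2)2, (−)-MIB (cat.), toluene, −20 °C
Reagents that add atoms: divinylzinc C=C[Zn]C=C
Why: Amino-alcohol-catalysed asymmetric addition of divinylzinc to the aldehyde sets C2 by Si-face delivery; the enol ester is inert to the organozinc reagent.

Step 12
Reactants: 17 fragment 2; 13 fragment 1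
Product: 19 di-tert-butylsilaketal triene (O2–Si–O9 tether between dienyl butyrate and enal), via silyl triflate 18 (not isolated)
Conditions: tBu2Si(OTf)2, 2,6-lutidine, CH2Cl2, −78 °C; then 13, −78 °C to rt
Reagents that add atoms: di-tert-butylsilyl bis(trifluoromethanesulfonate) CC(C)(C)[Si](OS(=O)(=O)C(F)(F)F)(OS(=O)(=O)C(F)(F)F)C(C)(C)C
Why: Stepwise unsymmetrical silaketal formation: the dienol displaces one triflate at low temperature and the secondary 9-OH of 13 displaces the second on warming, the tertiary 8-OH staying free.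

Step 13
Reactants: 19 silaketal triene
Product: 20 cycloadduct: ring A cyclohexene (C13=C14) trans-fused to the seven-membered 1,3-dioxa-2-silepane; C11 bears the C20 methyl (β) and CHO (α), C12 the butyrate (α), C1 the C15 methyl (β), C2 a vinyl group
Conditions: toluene (5 mM), BHT (cat.), 140 °C, sealed tube
Reagents that add atoms: none
Why: Thermal type 1 intramolecular Diels–Alder reaction of a silaketal-tethered triene, the closest known class being silicon-tethered cycloadditions of dienols with hydroxy dienophiles. Ring A closes by a concerted suprafacial [4+2] addition (C1–C10 and C11–C12), and the seven-membered dioxasilepane closes as the trans-fused tether ring through the transition state with the formyl group endo and the tether exo. The E,E diene geometry relates C12 (acyloxy outside) to C1 (C2 outside, C15 methyl inside), the E enal relates C10 to C11, and the endo formyl group links the two pairs so that O12, C2 and CHO end on one face. The absolute sense should follow from C9, where A(1,3) strain with the cis C20 methyl holds H9 in the enal plane so that the diene tethered through O9 reaches only the face opposite C8; C2 reinforces this by turning its hydrogen toward the C15 methyl. Regiochemistry is enforced by the tether and is also the electronically preferred ortho orientation of a 1-acyloxy diene with an enal.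

Step 14
Reactants: 20 cycloadduct
Product: 22 11-hydroxy 13,14-α-epoxide (12-butyrate, silaketal, acetonide and tert-butyl ester retained), via formate 21 (not isolated)
Conditions: mCPBA, NaHCO3, CH2Cl2, 0 °C to rt; then KHCO3, MeOH, 0 °C
Reagents that add atoms: 3-chloroperbenzoic acid OOC(=O)c1cccc(Cl)c1
Why: Baeyer–Villiger oxidation of the neopentyl aldehyde (tertiary C11 migrates with retention) and Prilezhaev epoxidation of C13=C14 from the α face, the β face being screened by the axial C15 and C20 methyl groups; mild methanolysis then removes the formate.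

Step 15
Reactants: 22 hydroxy epoxide
Product: 23 6,7-diol
Conditions: AcOH–H2O–THF (3:1:1), 40 °C
Reagents that add atoms: none
Why: Aqueous acetic acid hydrolyses the terminal dioxolane, while the di-tert-butylsilaketal, the epoxide and the hindered tert-butyl ester should persist.

Step 16
Reactants: 23 6,7-diol
Product: 25 (6R)-dienyl carbinol (C5 bears the C16 methylene and a vinyl group; 6-OH syn to 7-OH), via hydroxy aldehyde 24 (not isolated)
Conditions: TEMPO (cat.), N-chlorosuccinimide, Bu4NCl (cat.), CH2Cl2–aq. buffer pH 8.6, 0 °C; then In powder, 1,4-dibromobut-2-yne, THF–H2O, rt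
Reagents that add atoms: 1,4-dibromobut-2-yne BrCC#CCBr
Why: Selective nitroxyl oxidation of the primary alcohol, then indium-mediated Barbier-type 1,3-butadien-2-ylation in aqueous medium, in which chelation of indium by the free 7-OH and the aldehyde (Cram chelate) should set C6 syn to O7.

Step 17
Reactants: 25 dienyl carbinol
Product: 26 γ-lactone (C19–O7; 8-OH and 17-methyl cis as in the target)
Conditions: TsOH·H2O (cat.), CH2Cl2, rt
Reagents that add atoms: none
Why: Acid-catalysed intramolecular transesterification closes the five-membered lactone on O7 in preference to the six-membered alternative on O6; the β-shielded, acyloxy-deactivated epoxide should tolerate catalytic acid.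

Step 18
Reactants: 26 lactone
Product: 27 (6S)-allylic chloride
Conditions: PPh3, hexachloroacetone, CH2Cl2, −20 to 0 °C
Reagents that add atoms: hexachloroacetone ClC(Cl)(Cl)C(=O)C(Cl)(Cl)Cl
Why: Appel-type chlorination converts the secondary allylic alcohol into the chloride by SN2 displacement with inversion at C6 and without allylic transposition; the tertiary alcohols do not react.

Step 19
Reactants: 27 chloride
Product: 28 silylene-bridged tricycle with ring B closed (3Z olefin, C5 exo-methylene)
Conditions: second-generation Grubbs catalyst (cat.), toluene (1 mM), 80 °C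
Reagents that add atoms: none
Why: Ring-closing metathesis between the C2 vinyl group and the monosubstituted terminus of the butadiene closes the ten-membered ring; ring strain and the silylene bridge (C3 and C8 cis on the seven-membered ring) should favour the Z olefin.

Step 20
Reactants: 28 bridged tricycle
Product: 29 2,9-diol
Conditions: HF·pyridine, pyridine, THF, 0 °C to rt
Reagents that add atoms: none
Why: Fluoride cleaves both Si–O bonds of the silylene and releases the 2- and 9-hydroxyls without affecting the esters, the epoxide or the chloride.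

Step 21
Reactants: 29 2,9-diol
Product: 30 CNP0273377.1 (target)
Conditions: Ac2O, pyridine, DMAP (cat.), CH2Cl2, 0 °C to rt
Reagents that add atoms: acetic anhydride CC(=O)OC(C)=O
Why: Acetylation of the two secondary alcohols; the tertiary 8- and 11-hydroxyls are not acylated under these conditions.

**Compound list**
1 | L-arabinose (open-chain form) | O=C[C@H](O)[C@@H](O)[C@@H](O)CO | starting material
2 | 5-O-(tert-butyldiphenylsilyl)-L-arabinofuranose | OC1O[C@@H](CO[Si](c2ccccc2)(c2ccccc2)C(C)(C)C)[C@H](O)[C@H]1O | intermediate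
3 | 5-O-(tert-butyldiphenylsilyl)-1,2-O-isopropylidene-β-L-arabinofuranose | CC1(C)O[C@H]2O[C@@H](CO[Si](c3ccccc3)(c3ccccc3)C(C)(C)C)[C@H](O)[C@H]2O1 | intermediate
4 | 5-O-(tert-butyldiphenylsilyl)-1,2-O-isopropylidene-β-L-threo-pentofuranos-3-ulose | CC1(C)O[C@H]2O[C@@H](CO[Si](c3ccccc3)(c3ccccc3)C(C)(C)C)C(=O)[C@H]2O1 | intermediate
5 | tert-butyl propanoate | CCC(=O)OC(C)(C)C | starting material
6 | tert-butyl (2R)-2-[5-O-(tert-butyldiphenylsilyl)-1,2-O-isopropylidene-β-L-lyxofuranos-3-C-yl]propanoate | CC1(C)O[C@H]2O[C@@H](CO[Si](c3ccccc3)(c3ccccc3)C(C)(C)C)[C@](O)([C@@H](C)C(=O)OC(C)(C)C)[C@H]2O1 | intermediate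
7 | lactol from 6 (anomeric mixture) | OC1O[C@@H](CO[Si](c2ccccc2)(c2ccccc2)C(C)(C)C)[C@](O)([C@@H](C)C(=O)OC(C)(C)C)[C@H]1O | intermediate
8 | open-chain 6,7,8,9-tetrol, 10-O-TBDPS, tert-butyl ester | OC[C@H](O)[C@@](O)([C@@H](C)C(=O)OC(C)(C)C)[C@@H](O)CO[Si](c1ccccc1)(c1ccccc1)C(C)(C)C | intermediate
9 | 6,7-O-isopropylidene derivative of 8 | CC1(C)OC[C@H](O1)[C@@](O)([C@@H](C)C(=O)OC(C)(C)C)[C@@H](O)CO[Si](c1ccccc1)(c1ccccc1)C(C)(C)C | intermediate
10 | 8,9,10-triol with 6,7-acetonide | CC1(C)OC[C@H](O1)[C@@](O)([C@@H](C)C(=O)OC(C)(C)C)[C@@H](O)CO | intermediate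
11 | 2-(triphenylphosphoranylidene)propanal | CC(C=O)=P(c1ccccc1)(c1ccccc1)c1ccccc1 | starting material
12 | 9-hydroxy C10 aldehyde | CC1(C)OC[C@H](O1)[C@@](O)([C@@H](C)C(=O)OC(C)(C)C)[C@@H](O)C=O | intermediate
13 | fragment 1, E enal | CC1(C)OC[C@H](O1)[C@@](O)([C@@H](C)C(=O)OC(C)(C)C)[C@@H](O)/C=C(\C)C=O | intermediate
14 | tetrabutylammonium (E)-3-oxoprop-1-en-1-olate | CCCC[N+](CCCC)(CCCC)CCCC.[O-]/C=C/C=O | starting material
15 | (E)-3-oxoprop-1-en-1-yl butanoate | CCCC(=O)O/C=C/C=O | intermediate
16 | (1E,3E)-4-methyl-5-oxopenta-1,3-dien-1-yl butanoate | CCCC(=O)O/C=C/C=C(\C)C=O | intermediate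
17 | fragment 2, (1E,3E,5S)-5-hydroxy-4-methylhepta-1,3,6-trien-1-yl butanoate | CCCC(=O)O/C=C/C=C(\C)[C@@H](O)C=C | intermediate
18 | di-tert-butylsilyl triflate of 17 | CCCC(=O)O/C=C/C=C(\C)[C@H](C=C)O[Si](OS(=O)(=O)C(F)(F)F)(C(C)(C)C)C(C)(C)C | intermediate
19 | di-tert-butylsilaketal triene | CCCC(=O)O/C=C/C=C(\C)[C@H](C=C)O[Si](C(C)(C)C)(C(C)(C)C)O[C@@H](/C=C(\C)C=O)[C@](O)([C@@H](C)C(=O)OC(C)(C)C)[C@@H]1COC(C)(C)O1 | intermediate
20 | Diels–Alder adduct (ring A cyclohexene, 11-CHO) | C=C[C@@H]1O[Si](C(C)(C)C)(C(C)(C)C)O[C@H]([C@](O)([C@@H](C)C(=O)OC(C)(C)C)[C@@H]3COC(C)(C)O3)[C@H]2[C@](C)(C=O)[C@H](OC(=O)CCC)C=C[C@]12C | intermediate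
21 | 11-formate 13,14-epoxide | C=C[C@@H]1O[Si](C(C)(C)C)(C(C)(C)C)O[C@H]([C@](O)([C@@H](C)C(=O)OC(C)(C)C)[C@@H]3COC(C)(C)O3)[C@H]2[C@](C)(OC=O)[C@H](OC(=O)CCC)[C@@H]4O[C@@H]4[C@]12C | intermediate
22 | 11-hydroxy 13,14-epoxide | C=C[C@@H]1O[Si](C(C)(C)C)(C(C)(C)C)O[C@H]([C@](O)([C@@H](C)C(=O)OC(C)(C)C)[C@@H]3COC(C)(C)O3)[C@H]2[C@](C)(O)[C@H](OC(=O)CCC)[C@@H]4O[C@@H]4[C@]12C | intermediate
23 | 6,7-diol | C=C[C@@H]1O[Si](C(C)(C)C)(C(C)(C)C)O[C@H]([C@](O)([C@@H](C)C(=O)OC(C)(C)C)[C@@H](O)CO)[C@H]2[C@](C)(O)[C@H](OC(=O)CCC)[C@@H]4O[C@@H]4[C@]12C | intermediate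
24 | 7-hydroxy C6 aldehyde | C=C[C@@H]1O[Si](C(C)(C)C)(C(C)(C)C)O[C@H]([C@](O)([C@@H](C)C(=O)OC(C)(C)C)[C@@H](O)C=O)[C@H]2[C@](C)(O)[C@H](OC(=O)CCC)[C@@H]4O[C@@H]4[C@]12C | intermediate
25 | (6R)-dienyl carbinol | C=C[C@@H]1O[Si](C(C)(C)C)(C(C)(C)C)O[C@H]([C@](O)([C@@H](C)C(=O)OC(C)(C)C)[C@@H](O)[C@H](O)C(=C)C=C)[C@H]2[C@](C)(O)[C@H](OC(=O)CCC)[C@@H]4O[C@@H]4[C@]12C | intermediate
26 | γ-lactone with 6-OH | C=C[C@@H]1O[Si](C(C)(C)C)(C(C)(C)C)O[C@H]([C@]5(O)[C@@H](C)C(=O)O[C@H]5[C@H](O)C(=C)C=C)[C@H]2[C@](C)(O)[C@H](OC(=O)CCC)[C@@H]4O[C@@H]4[C@]12C | intermediate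
27 | (6S)-chloride | C=C[C@@H]1O[Si](C(C)(C)C)(C(C)(C)C)O[C@H]([C@]5(O)[C@@H](C)C(=O)O[C@H]5[C@@H](Cl)C(=C)C=C)[C@H]2[C@](C)(O)[C@H](OC(=O)CCC)[C@@H]4O[C@@H]4[C@]12C | intermediate
28 | 2,9-O-di-tert-butylsilylene briarane (ring B closed) | C=C1/C=C\[C@H](O[Si]5(C(C)(C)C)C(C)(C)C)[C@@]2(C)[C@H]3O[C@H]3[C@@H](OC(=O)CCC)[C@@](C)(O)[C@@H]2[C@H](O5)[C@]2(O)[C@@H](C)C(=O)O[C@H]2[C@H]1Cl | intermediate
29 | 2,9-diol | C=C1/C=C\[C@H](O)[C@@]2(C)[C@H]3O[C@H]3[C@@H](OC(=O)CCC)[C@@](C)(O)[C@@H]2[C@H](O)[C@]2(O)[C@@H](C)C(=O)O[C@H]2[C@H]1Cl | intermediate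
30 | CNP0273377.1 | C=C1/C=C\[C@H](OC(C)=O)[C@@]2(C)[C@H]3O[C@H]3[C@@H](OC(=O)CCC)[C@@](C)(O)[C@@H]2[C@H](OC(C)=O)[C@]2(O)[C@@H](C)C(=O)O[C@H]2[C@H]1Cl | target

Total step count: 21. Longest linear sequence: 18 steps (steps 1–8 and 12–21).

**Steps most likely to fail**

Step 13. The Z-disposed C15 methyl at the diene terminus slows the thermal cycloaddition, so at the temperature needed the endo, trans-fused preference may erode or the dienyl ester may decompose. The fallback sets out from 19 and comes back at 20. The enal of 19 would be converted with MeOSiMe3 and catalytic TMSOTf at −78 °C into dimethyl acetal F1. The same Lewis acid ionises the acetal to an alkoxy-allyl cation, a much stronger dienophile, and the tethered ionic Diels–Alder reaction should proceed between −78 and −40 °C to acetal cycloadduct F2 through the same formyl-endo, tether-exo arrangement. Chemoselective cleavage of the aldehyde-derived acetal in the presence of the isopropylidene ketal (TESOTf, 2,4,6-collidine, then water) would return 20.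

Step 19. Closure of the strained ten-membered ring may lose to oligomerisation, to engagement of the 1,1-disubstituted alkene of the diene, or to formation of the E olefin, because the silylene bridge may hold the two olefinic arms unfavourably. The fallback sets out from 27 and comes back at 30. The bridge would be cleaved first with HF·pyridine to diol F3, which would be acetylated (Ac2O, pyridine, DMAP) to diacetate F4. Ring-closing metathesis of this conformationally free triene with the second-generation Grubbs catalyst at high dilution would then form ring B as the last step and give 30 directly.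

Step 4. Facial discrimination at the enolate carbon may be poor, so that C17 forms as a mixture while C8 stays secure. The fallback sets out from 4 and comes back at 6. Addition of the lithium enolate of tert-butyl acetate to 4 would give, with the same exo selectivity, hydroxy ester F5, which has no C17 stereocentre. Double deprotonation (LiN(iPr)2, 2.2 equiv) and methylation with MeI (Fráter–Seebach alkylation of the chelated alkoxide enolate, the electrophile entering past the ring-oxygen flank) would then install the C17 methyl and give 6.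

Further compounds
F1 | step 13 | dimethyl acetal of silaketal triene 19 | CCCC(=O)O/C=C/C=C(\C)[C@H](C=C)O[Si](C(C)(C)C)(C(C)(C)C)O[C@@H](/C=C(\C)C(OC)OC)[C@](O)([C@@H](C)C(=O)OC(C)(C)C)[C@@H]1COC(C)(C)O1
F2 | step 13 | dimethyl acetal of cycloadduct 20 | C=C[C@@H]1O[Si](C(C)(C)C)(C(C)(C)C)O[C@H]([C@](O)([C@@H](C)C(=O)OC(C)(C)C)[C@@H]3COC(C)(C)O3)[C@H]2[C@](C)(C(OC)OC)[C@H](OC(=O)CCC)C=C[C@]12C
F3 | step 19 | 2,9-diol from chloride 27 (ring B open) | C=CC(=C)[C@H](Cl)[C@@H]1OC(=O)[C@H](C)[C@@]1(O)[C@@H](O)[C@H]2[C@](C)(O)[C@H](OC(=O)CCC)[C@@H]3O[C@@H]3[C@]2(C)[C@@H](O)C=C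
F4 | step 19 | 2,9-diacetate triene (ring B open) | C=CC(=C)[C@H](Cl)[C@@H]1OC(=O)[C@H](C)[C@@]1(O)[C@@H](OC(C)=O)[C@H]2[C@](C)(O)[C@H](OC(=O)CCC)[C@@H]3O[C@@H]3[C@]2(C)[C@@H](OC(C)=O)C=C
F5 | step 4 | tert-butyl 2-[5-O-(tert-butyldiphenylsilyl)-1,2-O-isopropylidene-β-L-lyxofuranos-3-C-yl]acetate | CC1(C)O[C@H]2O[C@@H](CO[Si](c3ccccc3)(c3ccccc3)C(C)(C)C)[C@](O)(CC(=O)OC(C)(C)C)[C@H]2O1
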